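## The problem

The target 19 is a fully substituted acylphloroglucinol. Benzene ring A carries the chromanone carbonyl carbon at C4a, hydroxyls at C5 and C7, a prenyl group at C6, the ring oxygen O1 at C8a, and at C8 a methyl hexanoate chain bound through its C3 (Cβ). Ring B is a 2,3-dimethyl-dihydropyranone fused along C4a–C8a.

C6 and C8 are activated by the same pair of oxygens, so each substituent needs a structural reason to go to its own carbon. Of the three stereocenters, C2 and C3 are adjacent and trans. C3 lies alpha to the C4 ketone and can equilibrate to the more stable trans arrangement once C2 is fixed, so only C2 needs absolute control in ring B. Cβ is joined to C2 only through C8, C8a and O1 and a freely rotating aryl–carbon bond, so the ring cannot be trusted to control it and a reagent must.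

Several groups limit the conditions:
- The prenyl group closes onto either flanking phenol under strong acid and does not survive hydrogenation or oxidants.
- The chromanone can open by retro-oxa-Michael reaction under strong base, which would erase C2.
- The phenol at C7 sits 1,6 to the ester carbonyl and can close a lactone.

The enabling feature is the array C7(OH)–C8–Cβ. A free phenol ortho to a benzylic carbon is a latent o-quinone methide, and the neighbouring Cα is an acetate carbon that a malonate can deliver.

## Retrosynthesis

**19 to 18.** The ester C–O bond is cut, so that 19 becomes the methanolysis product of dihydrocoumarin 18, in which O7 acylates the chain. Planning through the lactone accepts what the 1,6-relationship would do on heating anyway. It also keeps O7 acylated during the one hot step, so that the phenoxide cannot expel the chain. The forward reaction is a mild methoxide opening of an aryl ester.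

**18 to 16.** A methoxycarbonyl group is added back at Cα, which turns the acetate carbon into a malonate carbon. The forward step is lactonisation to 17 followed by Krapcho dealkoxycarbonylation. Malonate 16 has no extra stereocenter of consequence and is the direct product of a catalytic asymmetric C–C bond formation.

**16 to 13 and 14 (through 15).** The Cα–Cβ bond is cut.
- Against cutting C8–Cβ: that would require the crowded, ketone-deactivated arene to be the nucleophile towards an aliphatic acceptor under catalyst control.
- Against cutting Cβ–propyl: that would require an organocopper addition in the presence of the ketone and two free phenols.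
- For cutting Cα–Cβ: the arene becomes the electrophile as o-quinone methide 15, released from sulfone 13 by base, and the nucleophile is dimethyl malonate 14. A chiral squaramide must choose the face of the exocyclic carbon.

**13 to 10, 11 and 12.** The C8–Cβ and Cβ–S bonds are cut in a three-component condensation of phenol 10, butanal 11 and sulfinate 12. C8 is the only unsubstituted aromatic carbon of 10, so the forward reaction has no regiochemical choice. It only has to outrun attack of a second phenol molecule.

**10 to 9 to 7 (through 8).** After the two methoxymethyl ethers are restored (9), the C2–CH3 bond is cut. The forward step is a copper-catalysed asymmetric methyl addition to chromone 7, giving enolate 8, whose protonation and equilibration set C3 trans. Chromone 7 is flat and achiral, so everything before it can be done without regard to stereochemistry.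

**7 to 6 to 5 to 4 to 3.** The prenyl group is traced back to an allyl group (cross-metathesis with 2-methylbut-2-ene, 5 to 6), and the C6–allyl bond to an O5-allyl ether (aromatic Claisen rearrangement, 4 to 5). From O5 the only ortho carbon bearing hydrogen is C6, so the rearrangement is regiospecific. This is preferred to direct C-prenylation, which would give C6 and C8 mixtures. It requires O7 to be masked first (3) and O5 to be protected afterwards (7). Doing the hot Claisen step and the basic alkylations on the chromone protects the later stereocenters from them.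

**3 to 2 to 1.** Chromone 2 is flopropione 1 plus one carbon (C2) from dimethylformamide. The C7 hydroxyl of 2 is the more acidic, non-chelated one, so it takes the first methoxymethyl group selectively.

## Roads not taken

**Alternative 1: carbene-catalysed hydroacylation closing ring B.**
- Cut: the C3–C4 bond of the chromanone.
- Forward step: 2-[(2S)-but-3-en-2-yloxy]-4,6-bis(methoxymethoxy)benzaldehyde A1 is converted by an N-heterocyclic carbene into a Breslow intermediate. This adds across the terminal alkene to close ring B and give (2S,3S)-5,7-bis(methoxymethoxy)-2,3-dimethylchroman-4-one A2.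
- Merits: C2 comes from an enantiopure allylic alcohol, so no asymmetric catalyst is needed for ring B. In certainty of absolute configuration at C2 this is better than the copper step of the chosen plan.
- Weak points: the aldehyde of A1 is flanked by two ortho oxygens and is electron-rich, which slows Breslow intermediate formation. Hydroacylation of unactivated alkenes needs heat, and A1 is an aryl allyl ether that can undergo Claisen rearrangement under the same conditions. Making the hindered secondary aryl allyl ether risks allylic transposition.
- Comparison: A2 lacks the prenyl group, so the O-allylation, Claisen step at about 190 °C and metathesis would have to be run on the stereodefined chromanone. It does not address Cβ at all. It replaces steps 1–8 of the chosen route with a sequence of similar length, so the chosen plan gives up little here; it gains in running the aromatic substitution before any stereocenter exists.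

**Alternative 2: asymmetric methyl addition to a 3-methylchromone as the central step.**
- Cut: the C2–CH3 bond.
- Forward step: MeMgBr with CuBr·SMe2 and a chiral ferrocenyl diphosphine adds to 5,7-bis(benzyloxy)-3-methylchromen-4-one A3, giving (2S,3S)-5,7-bis(benzyloxy)-2,3-dimethylchroman-4-one A4 after trans-selective protonation.
- Merits: short (about three steps from flopropione to A4), and the substrate is less hindered than chromone 7 of the chosen route. In these two respects it is better.
- Weak points: benzyl ethers must be removed by hydrogenolysis, which is possible only before the prenyl group exists. Prenylation then has to be carried out on the stereodefined chromanone. As a strategy it solves only ring B and leaves Cβ open.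
- Comparison: the chosen plan does not reject this reaction. It uses the same transformation as step 7, on a chromone that already carries the prenyl group and acid-labile ethers. It pays with a more crowded substrate for the methyl addition.

**Alternative 3: carbene-catalysed oxidative annulation with a hexenoyl unit.**
- Cut: C8–Cβ and O7–C(=O) together.
- Forward step: a chiral triazolium-derived carbene and a quinone oxidant convert (E)-hex-2-enal A5 into an unsaturated acyl azolium, which is attacked by C8 of phenol 10 and then acylates O7. The product is (2S,3S,10R)-5-hydroxy-2,3-dimethyl-6-(3-methylbut-2-enyl)-10-propyl-2,3,9,10-tetrahydro-4H,8H-pyrano[2,3-f]chromene-4,8-dione A6, the same compound as lactone 18.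
- Merits: one step from 10 to 18 instead of three, with no sulfone, no malonate and no decarboxylation. In step count it is clearly better.
- Weak points: the arene must act as the carbon nucleophile at its most crowded position while deactivated by the C4 ketone. Simple O-acylation of O7 or O5 without C–C bond formation is a dead end. Enantiocontrol has to be exerted on an aliphatic enal. The stoichiometric quinone oxidant meets an electron-rich prenylated phenol that is itself oxidisable.
- Comparison: the chosen plan sets against the two extra steps an oxidant-free medium, an electrophilic role for the arene that suits its substitution, and a stable, purifiable adduct 16 before the lactone is formed.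

Key step: step 10

Assumption: the sense of induction of the ferrocenyl diphosphine in step 7 and of the cinchona squaramide in step 10 is not assigned in advance; a first run shows which enantiomer of the ligand and which pseudoenantiomer of the squaramide give 2S and 1R as written, and nothing else depends on the choice.

## Route

Step 1
Reactants: 1 flopropione (1-(2,4,6-trihydroxyphenyl)propan-1-one)
Product: 2 5,7-dihydroxy-3-methyl-4H-chromen-4-one
Conditions: BF3·OEt2, DMF, 50 °C; MsCl, 80 °C; aq. NaOAc
Reagents that add atoms: N,N-dimethylformamide, CN(C)C=O
Why: Vilsmeier–Haack-type formylation of the alpha-methylene of the boron-chelated o-hydroxyaryl ketone, followed by closure of an ortho hydroxyl onto the iminium carbon and loss of dimethylamine, is the standard one-carbon route to 3-substituted chromones and isoflavones from polyhydroxy ketones; the two ortho hydroxyls are equivalent, so only one chromone can form.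

Step 2
Reactants: 2 5,7-dihydroxy-3-methyl-4H-chromen-4-one
Product: 3 5-hydroxy-7-(methoxymethoxy)-3-methyl-4H-chromen-4-one
Conditions: MOMCl (1.1 equiv), iPr2NEt, DMF/CH2Cl2, 0 °C
Reagents that add atoms: chloromethyl methyl ether, COCCl
Why: Selective O-alkylation; the C7 hydroxyl is the more acidic and is not hydrogen-bonded, whereas the C5 hydroxyl is locked in a chelate with the C4 carbonyl and reacts far more slowly.

Step 3
Reactants: 3 5-hydroxy-7-(methoxymethoxy)-3-methyl-4H-chromen-4-one
Product: 4 7-(methoxymethoxy)-3-methyl-5-(prop-2-enyloxy)-4H-chromen-4-one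
Conditions: allyl bromide, K2CO3, DMF, 60 °C
Reagents that add atoms: allyl bromide, C=CCBr
Why: Williamson etherification; the chelated C5 phenol needs carbonate in a dipolar solvent and a reactive primary allylic halide, conditions under which the chromone and the acetal are stable.

Step 4
Reactants: 4 7-(methoxymethoxy)-3-methyl-5-(prop-2-enyloxy)-4H-chromen-4-one
Product: 5 5-hydroxy-7-(methoxymethoxy)-3-methyl-6-(prop-2-enyl)-4H-chromen-4-one
Conditions: PhNEt2, 190 °C
Reagents that add atoms: none
Why: Aromatic Claisen rearrangement; from O5 the only ortho carbon bearing hydrogen is C6, so the [3,3] shift and tautomerization place the allyl group there and nowhere else, and the basic amine solvent suppresses acid-induced cyclization of the new o-allylphenol.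

Step 5
Reactants: 5 5-hydroxy-7-(methoxymethoxy)-3-methyl-6-(prop-2-enyl)-4H-chromen-4-one
Product: 6 5-hydroxy-7-(methoxymethoxy)-3-methyl-6-(3-methylbut-2-enyl)-4H-chromen-4-one
Conditions: second-generation Grubbs catalyst RuCl2(=CHPh)(H2IMes)(PCy3) (5 mol %), 2-methylbut-2-ene (excess), CH2Cl2, 40 °C
Reagents that add atoms: 2-methylbut-2-ene, CC=C(C)C
Why: Olefin cross-metathesis of a terminal allylarene with 2-methylbut-2-ene is the standard conversion of allyl into prenyl; the electron-poor trisubstituted C2=C3 bond of the chromone does not take part.

Step 6
Reactants: 6 5-hydroxy-7-(methoxymethoxy)-3-methyl-6-(3-methylbut-2-enyl)-4H-chromen-4-one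
Product: 7 5,7-bis(methoxymethoxy)-3-methyl-6-(3-methylbut-2-enyl)-4H-chromen-4-one
Conditions: NaH, MOMCl, DMF, 0 → 23 °C
Reagents that add atoms: chloromethyl methyl ether, COCCl
Why: O-alkylation of the chelated, flanked C5 phenol through its sodium phenoxide; the acidic proton has to be removed before the Grignard step.

Step 7
Reactants: 7 5,7-bis(methoxymethoxy)-3-methyl-6-(3-methylbut-2-enyl)-4H-chromen-4-one
Product: 9 (2S,3S)-5,7-bis(methoxymethoxy)-2,3-dimethyl-6-(3-methylbut-2-enyl)chroman-4-one, via bromomagnesium enolate 8 (not isolated)
Conditions: MeMgBr, CuBr·SMe2 (5 mol %), the Josiphos ligand 1-[2-(diphenylphosphino)ferrocenyl]ethyldicyclohexylphosphine (6 mol %, whichever enantiomer leads to the 2S series), CH2Cl2, −78 °C; AcOH, −78 °C; Et3N, MeOH, 23 °C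
Reagents that add atoms: methylmagnesium bromide, C[Mg]Br
Why: Copper-catalysed asymmetric conjugate addition of a Grignard reagent to a chromone; the chiral copper–diphosphine complex selects the face of C2 and so sets 2S, while C3 is set by protonation of enolate 8 followed by amine-mediated equilibration towards the more stable trans isomer (equilibration may not be complete; the cis epimer is separable and can be re-equilibrated).

Step 8
Reactants: 9 (2S,3S)-5,7-bis(methoxymethoxy)-2,3-dimethyl-6-(3-methylbut-2-enyl)chroman-4-one
Product: 10 (2S,3S)-5,7-dihydroxy-2,3-dimethyl-6-(3-methylbut-2-enyl)chroman-4-one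
Conditions: 3 M aq. HCl, MeOH, 40 °C
Reagents that add atoms: none
Why: Acid-catalysed acetal exchange removes both methoxymethyl groups as dimethoxymethane; dilute methanolic HCl at this temperature is the usual way to unmask phenols next to a prenyl group without cyclization to the chroman, and it keeps C3 equilibrated through the enol without touching the C2–O1 bond.

Step 9
Reactants: 10 (2S,3S)-5,7-dihydroxy-2,3-dimethyl-6-(3-methylbut-2-enyl)chroman-4-one; 11 butanal; 12 sodium 4-methylbenzenesulfinate
Product: 13 (2S,3S)-5,7-dihydroxy-2,3-dimethyl-6-(3-methylbut-2-enyl)-8-[1-(4-methylphenylsulfonyl)butyl]chroman-4-one (both epimers at the sulfone carbon)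
Conditions: 11 (2 equiv), 12 (2 equiv), HCO2H, H2O/THF, 23 °C
Reagents that add atoms: none
Why: Three-component Mannich-type condensation of a phenol, an aldehyde and a sulfinic acid; C8 is the only unsubstituted aromatic carbon, the benzylic cation or methide formed after hydroxyalkylation is captured by the excess sulfinate, and the new sulfone carbon needs no control because both epimers give the same methide in step 10.

Step 10
Reactants: 13 (2S,3S)-5,7-dihydroxy-2,3-dimethyl-6-(3-methylbut-2-enyl)-8-[1-(4-methylphenylsulfonyl)butyl]chroman-4-one; 14 dimethyl malonate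
Product: 16 dimethyl 2-[(1R)-1-[(2S,3S)-5,7-dihydroxy-2,3-dimethyl-6-(3-methylbut-2-enyl)-4-oxochroman-8-yl]butyl]malonate, via o-quinone methide 15 (not isolated)
Conditions: 14 (3 equiv), the N-[3,5-bis(trifluoromethyl)phenyl]squaramide of 9-amino-9-deoxyepiquinine or 9-amino-9-deoxyepiquinidine (10 mol %, the pseudoenantiomer that delivers 16), aq. NaHCO3, PhMe, 0 → 23 °C
Reagents that add atoms: none
Why: Aqueous bicarbonate deprotonates the acidic C7 phenol of 13 and the phenoxide expels 4-methylbenzenesulfinate (E1cB) to give o-quinone methide 15 with C7=O and C8=CH–propyl, the same methide from either sulfone epimer. The squaramide NH groups hydrogen-bond the C7 carbonyl oxygen while the protonated quinuclidine holds the malonate enolate, which adds to the exocyclic carbon in a Michael-type 1,4-addition and forms the Cα–Cβ bond with rearomatization as the driving force. The closest known reaction is the squaramide-catalysed addition of malonates and other 1,3-dicarbonyl compounds to o-quinone methides released from 2-(1-arylsulfonylalkyl)phenols under biphasic base. No ring is closed. The new 1R center is set by the catalyst, which exposes one face of the methide; C2 is four bonds away across O1 and a rotating aryl–carbon bond, so little substrate bias is expected. Regioselectivity is secured by the substrate, because only C8 carries a benzylic leaving group beside a free phenol, O1 is an ether and C6 holds the prenyl group. Slow release of 15 at the interface keeps its concentration low, which limits tautomerization to the 8-(but-1-enyl)phenol and capture by a second phenoxide. Any 16 that lactonises in the flask to 17 is carried forward, since step 11 passes through 17.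

Step 11
Reactants: 16 dimethyl 2-[(1R)-1-[(2S,3S)-5,7-dihydroxy-2,3-dimethyl-6-(3-methylbut-2-enyl)-4-oxochroman-8-yl]butyl]malonate
Product: 18 (2S,3S,10R)-5-hydroxy-2,3-dimethyl-6-(3-methylbut-2-enyl)-10-propyl-2,3,9,10-tetrahydro-4H,8H-pyrano[2,3-f]chromene-4,8-dione, via 9-methoxycarbonyl lactone 17 (not isolated)
Conditions: LiCl, H2O (2 equiv), DMSO, 130 °C; dilute HCl work-up
Reagents that add atoms: none
Why: On heating, the C7 phenol closes onto one malonate ester (six-membered intramolecular transesterification, methanol distils out), which also blocks loss of the chain through the phenoxide; the resulting beta-ester lactone 17 then undergoes Krapcho dealkoxycarbonylation by chloride attack at the methyl group, decarboxylation and protonation, with Cβ untouched.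

Step 12
Reactants: 18 (2S,3S,10R)-5-hydroxy-2,3-dimethyl-6-(3-methylbut-2-enyl)-10-propyl-2,3,9,10-tetrahydro-4H,8H-pyrano[2,3-f]chromene-4,8-dione
Product: 19 methyl (3R)-3-[(2S,3S)-5,7-dihydroxy-2,3-dimethyl-6-(3-methylbut-2-enyl)-4-oxochroman-8-yl]hexanoate
Conditions: NaOMe (2.1 equiv), MeOH, 0 °C; AcOH, 0 °C
Reagents that add atoms: sodium methoxide, C[O-].[Na+]
Why: Methanolysis of an aryl lactone; the first equivalent of methoxide takes the C5 phenol proton and the second opens the lactone to the C7 phenoxide, whose stability drives the ring-opening, and the doubly charged ring is too electron-rich for enolization or retro-oxa-Michael opening of the chromanone; cold buffered quench avoids relactonisation, and final chromatography removes any C3 epimer.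

## Compound list

1 | flopropione, 1-(2,4,6-trihydroxyphenyl)propan-1-one | CCC(=O)c1c(O)cc(O)cc1O | starting material
2 | 5,7-dihydroxy-3-methyl-4H-chromen-4-one | Cc1coc2cc(O)cc(O)c2c1=O | intermediate
3 | 5-hydroxy-7-(methoxymethoxy)-3-methyl-4H-chromen-4-one | COCOc1cc(O)c2c(c1)occ(C)c2=O | intermediate
4 | 7-(methoxymethoxy)-3-methyl-5-(prop-2-enyloxy)-4H-chromen-4-one | C=CCOc1cc(OCOC)cc2occ(C)c(=O)c12 | intermediate
5 | 5-hydroxy-7-(methoxymethoxy)-3-methyl-6-(prop-2-enyl)-4H-chromen-4-one | C=CCc1c(OCOC)cc2occ(C)c(=O)c2c1O | intermediate
6 | 5-hydroxy-7-(methoxymethoxy)-3-methyl-6-(3-methylbut-2-enyl)-4H-chromen-4-one | CC(C)=CCc1c(OCOC)cc2occ(C)c(=O)c2c1O | intermediate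
7 | 5,7-bis(methoxymethoxy)-3-methyl-6-(3-methylbut-2-enyl)-4H-chromen-4-one | CC(C)=CCc1c(OCOC)cc2occ(C)c(=O)c2c1OCOC | intermediate
8 | bromomagnesium (2S)-5,7-bis(methoxymethoxy)-2,3-dimethyl-6-(3-methylbut-2-enyl)-2H-chromen-4-olate | CC(C)=CCc1c(OCOC)cc2O[C@@H](C)C(C)=C(O[Mg]Br)c2c1OCOC | intermediate
9 | (2S,3S)-5,7-bis(methoxymethoxy)-2,3-dimethyl-6-(3-methylbut-2-enyl)chroman-4-one | CC(C)=CCc1c(OCOC)cc2O[C@@H](C)[C@H](C)C(=O)c2c1OCOC | intermediate
10 | (2S,3S)-5,7-dihydroxy-2,3-dimethyl-6-(3-methylbut-2-enyl)chroman-4-one | CC(C)=CCc1c(O)cc2O[C@@H](C)[C@H](C)C(=O)c2c1O | intermediate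
11 | butanal | CCCC=O | starting material
12 | sodium 4-methylbenzenesulfinate | Cc1ccc(S(=O)[O-])cc1.[Na+] | starting material
13 | (2S,3S)-5,7-dihydroxy-2,3-dimethyl-6-(3-methylbut-2-enyl)-8-[1-(4-methylphenylsulfonyl)butyl]chroman-4-one, epimer mixture at the sulfone carbon | CCCC(S(=O)(=O)c1ccc(C)cc1)c1c(O)c(CC=C(C)C)c(O)c2c1O[C@@H](C)[C@H](C)C2=O | intermediate
14 | dimethyl malonate | COC(=O)CC(=O)OC | starting material
15 | (2S,3S,8E)-8-butylidene-5-hydroxy-2,3-dimethyl-6-(3-methylbut-2-enyl)-2,3-dihydro-4H-chromene-4,7(8H)-dione | CCC/C=C1/C(=O)C(CC=C(C)C)=C(O)C2=C1O[C@@H](C)[C@H](C)C2=O | intermediate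
16 | dimethyl 2-[(1R)-1-[(2S,3S)-5,7-dihydroxy-2,3-dimethyl-6-(3-methylbut-2-enyl)-4-oxochroman-8-yl]butyl]malonate | CCC[C@H](C(C(=O)OC)C(=O)OC)c1c(O)c(CC=C(C)C)c(O)c2c1O[C@@H](C)[C@H](C)C2=O | intermediate
17 | methyl (2S,3S,10R)-5-hydroxy-2,3-dimethyl-6-(3-methylbut-2-enyl)-4,8-dioxo-10-propyl-2,3,9,10-tetrahydro-4H,8H-pyrano[2,3-f]chromene-9-carboxylate, both C9 epimers | CCC[C@@H]1C(C(=O)OC)C(=O)Oc2c(CC=C(C)C)c(O)c3c(c21)O[C@@H](C)[C@H](C)C3=O | intermediate
18 | (2S,3S,10R)-5-hydroxy-2,3-dimethyl-6-(3-methylbut-2-enyl)-10-propyl-2,3,9,10-tetrahydro-4H,8H-pyrano[2,3-f]chromene-4,8-dione | CCC[C@@H]1CC(=O)Oc2c(CC=C(C)C)c(O)c3c(c21)O[C@@H](C)[C@H](C)C3=O | intermediate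
19 | methyl (3R)-3-[(2S,3S)-5,7-dihydroxy-2,3-dimethyl-6-(3-methylbut-2-enyl)-4-oxochroman-8-yl]hexanoate | CCC[C@H](CC(=O)OC)c1c(O)c(CC=C(C)C)c(O)c2c1O[C@@H](C)[C@H](C)C2=O | target

## Step count and risks

Total: 12 steps. Longest linear sequence: 12 steps, from flopropione 1 to 19.

**Step 10 (key step).**
- What may go wrong: poor enantioface selection. The C6 prenyl group crowds the C7 oxygen that the squaramide has to bind, and the methide may be released as a mixture of double-bond geometries that give opposite configurations at Cβ. The propyl-substituted methide may also be lost by tautomerization to the styrene or by capture by a second phenoxide.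
- Fallback: set out from phenol 10 and form the C8–Cβ bond instead, without a methide, by a tandem Knoevenagel, Friedel–Crafts-type Michael addition and lactonisation with butanal 11 and Meldrum's acid (pyridine, 80 °C).
  - Butanal and Meldrum's acid give 5-butylidene-2,2-dimethyl-1,3-dioxane-4,6-dione F1.
  - C8 of 10 adds to F1 to give 5-[1-[(2S,3S)-5,7-dihydroxy-2,3-dimethyl-6-(3-methylbut-2-enyl)-4-oxochroman-8-yl]butyl]-2,2-dimethyl-1,3-dioxane-4,6-dione F2 as both epimers at the new center.
  - O7 opens the dioxanedione with loss of acetone to give (2S,3S)-5-hydroxy-2,3-dimethyl-6-(3-methylbut-2-enyl)-4,8-dioxo-10-propyl-2,3,9,10-tetrahydro-4H,8H-pyrano[2,3-f]chromene-9-carboxylic acid F3, which decarboxylates.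
  - The products are lactone 18 and its epimer (2S,3S,10S)-5-hydroxy-2,3-dimethyl-6-(3-methylbut-2-enyl)-10-propyl-2,3,9,10-tetrahydro-4H,8H-pyrano[2,3-f]chromene-4,8-dione F4. Because C2 and C3 are already fixed, these are diastereomers and are separated by preparative chromatography.
  - The route is rejoined at 18, at the cost of the material that ends up as F4.

**Step 7.**
- What may go wrong: slow or unselective methyl transfer. MeMgBr is the least reactive Grignard reagent in copper-catalysed additions, and chromone 7 is electron-rich, alpha-substituted and crowded at O5. Competing 1,2-addition and incomplete equilibration at C3 are possible.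
- Fallback: set out from 7 and add methyl without a chiral catalyst, using the stoichiometric Gilman reagent Me2CuLi with Me3SiCl in THF at −78 °C. After equilibration this gives the racemic trans chromanone, that is 9 together with (2R,3R)-5,7-bis(methoxymethoxy)-2,3-dimethyl-6-(3-methylbut-2-enyl)chroman-4-one F5. The enantiomers are separated by preparative chromatography on a chiral stationary phase, and the route is rejoined at 9.

**Step 9.**
- What may go wrong: attack of a second molecule of 10 on the benzylic cation or methide to give a butylidene-bridged dimer; slow acid-induced closure of the prenyl group onto a phenol; loss of sulfinate from the electron-rich sulfone during purification.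
- Fallback: set out from 10 and run an acid-free Mannich (Betti-type) condensation with butanal 11 and pyrrolidine in EtOH. This gives (2S,3S)-5,7-dihydroxy-2,3-dimethyl-6-(3-methylbut-2-enyl)-8-[1-(pyrrolidin-1-yl)butyl]chroman-4-one F6, which is held as an internally hydrogen-bonded amine and does not dimerise. Exchange of the amine for sulfinate with 12 in buffered aqueous AcOH then gives 13, where the route is rejoined.

**Step 11.**
- What may go wrong: loss of configuration at Cβ by retro-Michael release of malonate from the phenoxide before the lactone has closed; partial hydrolysis of the lactone by the base that the Krapcho reaction generates; epimerization at C3 at 130 °C.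
- Fallback: set out from sulfone 13 and use Meldrum's acid in place of 14 under the same squaramide and bicarbonate conditions, with whichever pseudoenantiomer leads to the 1R adduct. This gives 5-[(1R)-1-[(2S,3S)-5,7-dihydroxy-2,3-dimethyl-6-(3-methylbut-2-enyl)-4-oxochroman-8-yl]butyl]-2,2-dimethyl-1,3-dioxane-4,6-dione F7. F7 lactonises with loss of acetone at or slightly above room temperature to (2S,3S,10R)-5-hydroxy-2,3-dimethyl-6-(3-methylbut-2-enyl)-4,8-dioxo-10-propyl-2,3,9,10-tetrahydro-4H,8H-pyrano[2,3-f]chromene-9-carboxylic acid F8, and this decarboxylates on gentle warming to 18, where the route is rejoined. Compounds 16 and 17 and the hot step are bypassed.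

## Further compounds

F1 | step 10 | 5-butylidene-2,2-dimethyl-1,3-dioxane-4,6-dione | CCCC=C1C(=O)OC(C)(C)OC1=O
F2 | step 10 | 5-[1-[(2S,3S)-5,7-dihydroxy-2,3-dimethyl-6-(3-methylbut-2-enyl)-4-oxochroman-8-yl]butyl]-2,2-dimethyl-1,3-dioxane-4,6-dione, both epimers at the butyl carbon | CCCC(C1C(=O)OC(C)(C)OC1=O)c1c(O)c(CC=C(C)C)c(O)c2c1O[C@@H](C)[C@H](C)C2=O
F3 | step 10 | (2S,3S)-5-hydroxy-2,3-dimethyl-6-(3-methylbut-2-enyl)-4,8-dioxo-10-propyl-2,3,9,10-tetrahydro-4H,8H-pyrano[2,3-f]chromene-9-carboxylic acid, epimer mixture at C9 and C10 | CCCC1C(C(=O)O)C(=O)Oc2c(CC=C(C)C)c(O)c3c(c21)O[C@@H](C)[C@H](C)C3=O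
F4 | step 10 | (2S,3S,10S)-5-hydroxy-2,3-dimethyl-6-(3-methylbut-2-enyl)-10-propyl-2,3,9,10-tetrahydro-4H,8H-pyrano[2,3-f]chromene-4,8-dione | CCC[C@H]1CC(=O)Oc2c(CC=C(C)C)c(O)c3c(c21)O[C@@H](C)[C@H](C)C3=O
F5 | step 7 | (2R,3R)-5,7-bis(methoxymethoxy)-2,3-dimethyl-6-(3-methylbut-2-enyl)chroman-4-one | CC(C)=CCc1c(OCOC)cc2O[C@H](C)[C@@H](C)C(=O)c2c1OCOC
F6 | step 9 | (2S,3S)-5,7-dihydroxy-2,3-dimethyl-6-(3-methylbut-2-enyl)-8-[1-(pyrrolidin-1-yl)butyl]chroman-4-one, epimer mixture at the amine-bearing carbon | CCCC(N1CCCC1)c1c(O)c(CC=C(C)C)c(O)c2c1O[C@@H](C)[C@H](C)C2=O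
F7 | step 11 | 5-[(1R)-1-[(2S,3S)-5,7-dihydroxy-2,3-dimethyl-6-(3-methylbut-2-enyl)-4-oxochroman-8-yl]butyl]-2,2-dimethyl-1,3-dioxane-4,6-dione | CCC[C@H](C1C(=O)OC(C)(C)OC1=O)c1c(O)c(CC=C(C)C)c(O)c2c1O[C@@H](C)[C@H](C)C2=O
F8 | step 11 | (2S,3S,10R)-5-hydroxy-2,3-dimethyl-6-(3-methylbut-2-enyl)-4,8-dioxo-10-propyl-2,3,9,10-tetrahydro-4H,8H-pyrano[2,3-f]chromene-9-carboxylic acid, both C9 epimers | CCC[C@@H]1C(C(=O)O)C(=O)Oc2c(CC=C(C)C)c(O)c3c(c21)O[C@@H](C)[C@H](C)C3=O
A1 | alternative 1 | 2-[(2S)-but-3-en-2-yloxy]-4,6-bis(methoxymethoxy)benzaldehyde | O=Cc1c(OCOC)cc(OCOC)cc1O[C@@H](C)C=C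
A2 | alternative 1 | (2S,3S)-5,7-bis(methoxymethoxy)-2,3-dimethylchroman-4-one | COCOc1cc(OCOC)c2c(c1)O[C@@H](C)[C@H](C)C2=O
A3 | alternative 2 | 5,7-bis(benzyloxy)-3-methyl-4H-chromen-4-one | Cc1coc2cc(OCc3ccccc3)cc(OCc3ccccc3)c2c1=O
A4 | alternative 2 | (2S,3S)-5,7-bis(benzyloxy)-2,3-dimethylchroman-4-one | c1c(OCc3ccccc3)cc(OCc3ccccc3)c2c1O[C@@H](C)[C@H](C)C2=O
A5 | alternative 3 | (E)-hex-2-enal | CCC/C=C/C=O
A6 | alternative 3 | (2S,3S,10R)-5-hydroxy-2,3-dimethyl-6-(3-methylbut-2-enyl)-10-propyl-2,3,9,10-tetrahydro-4H,8H-pyrano[2,3-f]chromene-4,8-dione | CCC[C@@H]1CC(=O)Oc2c(CC=C(C)C)c(O)c3c(c21)O[C@@H](C)[C@H](C)C3=O
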